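Everything rests on building ring A of the isoflavone half around an aryl–C8 bond that already exists, instead of coupling two hindered arenes. Heating 3-ethoxycyclobutenone with an aryl triisopropylsiloxyalkyne sets off a pericyclic cascade that forges C8–C8a, C6–C7 and C4a–C8a and delivers a 2-arylphloroglucinol. The step exploits the 1,3,5-trioxygenation of ring A. O1 appears as free phenol (ketene carbonyl), O7 as silyl ether (ynol oxygen) and O5 as ethyl ether, so the oxygens around aryl-bearing C8 differ from birth. The precursor is the O-silylated ynolate of a 2-methoxybenzoate whose masked formyl group later anchors the flavone.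

Key step: step 3

Remarks on the chemistry
- From step 3 on, ring A atoms carry isoflavone numbering (O1, C4a, C5 to C8, C8a).
- The C8–aryl axis has three ortho substituents, but the target carries no axial descriptor. All biaryls are taken as racemic about this axis and no step tries to control it.
- 3-Ethoxycyclobut-2-en-1-one is taken as a catalogue compound.
- The aldehyde is masked as a six-membered acetal. A 2-aryl-1,3-dioxolane can be lithiated at C2 by the excess n-BuLi of step 2 and then fragment to ethylene and a carboxylate on warming, and a 1,3-dioxane has no such pathway.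
- The alkene geometry of 14 to 17 is drawn E (oxygen substituent trans to the carbonyl group). It has no consequence, because step 8 erases it.
- After step 6 the silyl group has done its work. Losing it early would only lead to 22 ahead of time.

Step 1
Reactants: 1 methyl 5-formyl-2-methoxybenzoate
Product: 2 methyl 5-(5,5-dimethyl-1,3-dioxan-2-yl)-2-methoxybenzoate
Conditions: 2,2-dimethylpropane-1,3-diol, p-TsOH·H2O (cat.), toluene, reflux, Dean–Stark
Reagents that add atoms: 2,2-dimethylpropane-1,3-diol, OCC(C)(C)CO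
Why: Acid-catalysed acetalisation with azeotropic removal of water masks the aldehyde against the organolithium reagents of step 2 without touching the ester.

Step 2
Reactants: 2 methyl 5-(5,5-dimethyl-1,3-dioxan-2-yl)-2-methoxybenzoate
Product: 5 {[5-(5,5-dimethyl-1,3-dioxan-2-yl)-2-methoxyphenyl]ethynyloxy}triisopropylsilane, via lithium dibromoenolate 3 (not isolated), via lithium ynolate 4 (not isolated)
Conditions: CH2Br2, lithium 2,2,6,6-tetramethylpiperidide, THF, –78 °C, then 2; n-BuLi, –78 °C → rt; i-Pr3SiOTf, –78 → 0 °C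
Reagents that add atoms: dibromomethane, BrCBr; triisopropylsilyl trifluoromethanesulfonate, CC(C)[Si](OS(=O)(=O)C(F)(F)F)(C(C)C)C(C)C
Why: Kowalski ester homologation, in which acylation of LiCHBr2 gives the dibromoketone enolate, bromine–lithium exchange triggers a 1,2-shift of the electron-rich aryl group to the ynolate, and the bulky, hard silyl triflate should trap that anion on oxygen rather than on carbon.

Step 3
Reactants: 5 {[5-(5,5-dimethyl-1,3-dioxan-2-yl)-2-methoxyphenyl]ethynyloxy}triisopropylsilane; 6 3-ethoxycyclobut-2-en-1-one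
Product: 11 2-[5-(5,5-dimethyl-1,3-dioxan-2-yl)-2-methoxyphenyl]-5-ethoxy-3-(triisopropylsilyloxy)phenol, via vinylketene 7 (not isolated), via vinylcyclobutenone 8 (not isolated), via dienylketene 9 (not isolated), via cyclohexadienone 10 (not isolated)
Conditions: toluene, 80 → 110 °C, sealed vessel, 6 added slowly to a slight excess of 5
Reagents that add atoms: none
Why: Four-electron electrocyclic opening of 6 gives 3-ethoxyvinylketene 7, whose carbonyl carbon is attacked by the aryl-bearing alkyne carbon of 5 in a [2+2] cycloaddition (C8–C8a and C6–C7) to give vinylcyclobutenone 8. A second four-electron opening gives dienylketene 9, and ring A closes by thermal disrotatory six-electron electrocyclisation (C4a–C8a) to dienone 10, which tautomerises irreversibly to phenol 11. This is the Danheiser benzannulation of a cyclobutenone with a siloxyalkyne, a known route to resorcinol monosilyl ethers. No stereocentre survives, since the sp3 carbon of racemic 8 becomes aromatic C6. The step needs regioselectivity in the ketene–alkyne addition, and the polarisation of the ynol ether secures it by making the carbon remote from oxygen the nucleophile, which places the aryl group between the new hydroxyl and the silyloxy group. It also needs the ketene to meet the alkyne before it dimerises or acylates 11, which slow addition of 6 should ensure.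

Step 4
Reactants: 12 methyl 4-methoxyphenylacetate
Product: 13 methyl (Z)-3-hydroxy-2-(4-methoxyphenyl)acrylate (enol of the α-formyl ester)
Conditions: HCO2Me, NaH, THF, 0 °C → rt; 1 M HCl
Reagents that add atoms: methyl formate, COC=O
Why: Crossed Claisen condensation with non-enolisable methyl formate is driven by formation of the stabilised sodium enolate, and acidification should give the hydrogen-bonded Z enol.

Step 5
Reactants: 13 methyl (Z)-3-hydroxy-2-(4-methoxyphenyl)acrylate
Product: 14 methyl (E)-2-(4-methoxyphenyl)-3-(tosyloxy)acrylate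
Conditions: TsCl, Et3N, N-methylimidazole (cat.), CH2Cl2, 0 °C
Reagents that add atoms: p-toluenesulfonyl chloride, Cc1ccc(S(=O)(=O)Cl)cc1
Why: Enol O-sulfonylation under non-chelating amine conditions turns the hydroxyl into a leaving group on a vinylogous acyl carbon and should favour the E isomer, although either isomer serves.

Step 6
Reactants: 11 2-[5-(5,5-dimethyl-1,3-dioxan-2-yl)-2-methoxyphenyl]-5-ethoxy-3-(triisopropylsilyloxy)phenol; 14 methyl (E)-2-(4-methoxyphenyl)-3-(tosyloxy)acrylate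
Product: 15 methyl (E)-3-{2-[5-(5,5-dimethyl-1,3-dioxan-2-yl)-2-methoxyphenyl]-5-ethoxy-3-(triisopropylsilyloxy)phenoxy}-2-(4-methoxyphenyl)acrylate
Conditions: Cs2CO3, MeCN, rt → 50 °C
Reagents that add atoms: none
Why: Nucleophilic vinylic substitution by addition–elimination, in which the only free oxygen (the future O1) adds to the unhindered β-carbon of the acrylate and expels tosylate, while anhydrous carbonate leaves the silyl ether and the acetal alone.

Step 7
Reactants: 15 methyl (E)-3-{2-[5-(5,5-dimethyl-1,3-dioxan-2-yl)-2-methoxyphenyl]-5-ethoxy-3-(triisopropylsilyloxy)phenoxy}-2-(4-methoxyphenyl)acrylate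
Product: 16 (E)-3-{2-[5-(5,5-dimethyl-1,3-dioxan-2-yl)-2-methoxyphenyl]-5-ethoxy-3-(triisopropylsilyloxy)phenoxy}-2-(4-methoxyphenyl)acrylic acid
Conditions: LiOH·H2O, THF–H2O, rt → 40 °C; cold 0.5 M HCl to pH 4
Reagents that add atoms: lithium hydroxide, [Li+].[OH-]
Why: Saponification as practised on β-aryloxyacrylates, run without an alcohol cosolvent so that no alkoxide can displace the aryloxide at the β-carbon, and mild enough for the hindered silyl ether of an electron-rich ring.

Step 8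
Reactants: 16 (E)-3-{2-[5-(5,5-dimethyl-1,3-dioxan-2-yl)-2-methoxyphenyl]-5-ethoxy-3-(triisopropylsilyloxy)phenoxy}-2-(4-methoxyphenyl)acrylic acid
Product: 19 3-[5-ethoxy-3-(4-methoxyphenyl)-4-oxo-7-(triisopropylsilyloxy)-4H-chromen-8-yl]-4-methoxybenzaldehyde, via mixed anhydride 17 (not isolated), via isoflavone acetal 18 (not isolated)
Conditions: (CF3CO)2O, CH2Cl2, 0 °C → rt; concentrate; 2 M HCl, THF, 40 °C
Reagents that add atoms: water, O
Why: Intramolecular Friedel–Crafts acylation through the mixed trifluoroacetic anhydride, in which the acylium ion is also a vinylogous oxocarbenium ion whose C2–C3 bond rotates freely so the E geometry is no obstacle, blocked C8 leaves only C4a (ortho to O1 and OEt, para to OSi) open to attack, and the aqueous acid of the second stage hydrolyses the acetal while the aryl silyl ether holds.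

Step 9
Reactants: 20 2,4,6-trihydroxyacetophenone
Product: 21 1-[2,4-bis(benzyloxy)-6-hydroxyphenyl]ethanone
Conditions: BnBr (2.1 equiv), K2CO3, acetone, reflux
Reagents that add atoms: benzyl bromide, BrCc1ccccc1
Why: Williamson etherification should stop at the dibenzyl stage because the last hydroxyl is locked in a hydrogen bond to the acetyl carbonyl and is far less nucleophilic.

Step 10
Reactants: 19 3-[5-ethoxy-3-(4-methoxyphenyl)-4-oxo-7-(triisopropylsilyloxy)-4H-chromen-8-yl]-4-methoxybenzaldehyde; 21 1-[2,4-bis(benzyloxy)-6-hydroxyphenyl]ethanone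
Product: 23 8-{5-[(E)-3-(2,4-bis(benzyloxy)-6-hydroxyphenyl)-3-oxoprop-1-enyl]-2-methoxyphenyl}-5-ethoxy-7-hydroxy-3-(4-methoxyphenyl)-4H-chromen-4-one, via potassium phenoxide 22 (not isolated)
Conditions: KOH (50% aq., excess), EtOH–THF, rt; 1 M HCl
Reagents that add atoms: none
Why: Claisen–Schmidt condensation in which hydroxide first strips the silyl group from the acidic O7, the resulting phenoxide 22 feeds electron density into the pyranone and so shields C2 from hydroxide, and the enolate of 21 condenses with the aldehyde, with E1cB dehydration setting the thermodynamic E alkene.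

Step 11
Reactants: 23 8-{5-[(E)-3-(2,4-bis(benzyloxy)-6-hydroxyphenyl)-3-oxoprop-1-enyl]-2-methoxyphenyl}-5-ethoxy-7-hydroxy-3-(4-methoxyphenyl)-4H-chromen-4-one
Product: 24 8-{5-[5,7-bis(benzyloxy)-4-oxo-4H-chromen-2-yl]-2-methoxyphenyl}-5-ethoxy-7-hydroxy-3-(4-methoxyphenyl)-4H-chromen-4-one
Conditions: I2 (10 mol %), DMSO, 120 °C
Reagents that add atoms: none
Why: Iodine-catalysed cyclodehydrogenation of a 2'-hydroxychalcone, with DMSO re-oxidising the HI formed, is the standard flavone closure and tolerates benzyl, ethyl and methyl aryl ethers.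

Step 12
Reactants: 24 8-{5-[5,7-bis(benzyloxy)-4-oxo-4H-chromen-2-yl]-2-methoxyphenyl}-5-ethoxy-7-hydroxy-3-(4-methoxyphenyl)-4H-chromen-4-one
Product: 25 8-[5-(5,7-dihydroxy-4-oxo-4H-chromen-2-yl)-2-methoxyphenyl]-5,7-dihydroxy-3-(4-methoxyphenyl)-4H-chromen-4-one (CNP0117905.0)
Conditions: BCl3 (1 M in CH2Cl2, excess), pentamethylbenzene, CH2Cl2, –78 → 0 °C; H2O
Reagents that add atoms: none
Why: Lewis-acid ether cleavage in which BCl3 chelated between each C4 carbonyl and its peri oxygen dealkylates the 5-ethoxy and the flavone 5-benzyloxy groups, the remaining benzyl ether ionises readily with pentamethylbenzene as a non-basic cation trap, and the two unchelated aryl methyl ethers should be inert at this temperature.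

Compound list
1 | methyl 5-formyl-2-methoxybenzoate | COC(=O)c1cc(C=O)ccc1OC | starting material
2 | methyl 5-(5,5-dimethyl-1,3-dioxan-2-yl)-2-methoxybenzoate | COC(=O)c1cc(C2OCC(C)(C)CO2)ccc1OC | intermediate
3 | lithium 2,2-dibromo-1-[5-(5,5-dimethyl-1,3-dioxan-2-yl)-2-methoxyphenyl]ethenolate | [Li+].[O-]C(=C(Br)Br)c1cc(C2OCC(C)(C)CO2)ccc1OC | intermediate
4 | lithium [5-(5,5-dimethyl-1,3-dioxan-2-yl)-2-methoxyphenyl]ethynolate | [Li+].[O-]C#Cc1cc(C2OCC(C)(C)CO2)ccc1OC | intermediate
5 | {[5-(5,5-dimethyl-1,3-dioxan-2-yl)-2-methoxyphenyl]ethynyloxy}triisopropylsilane | COc1ccc(C2OCC(C)(C)CO2)cc1C#CO[Si](C(C)C)(C(C)C)C(C)C | intermediate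
6 | 3-ethoxycyclobut-2-en-1-one | CCOC1=CC(=O)C1 | starting material
7 | 3-ethoxybuta-1,3-dien-1-one (vinylketene) | C=C(OCC)C=C=O | intermediate
8 | 2-aryl-4-(1-ethoxyvinyl)-3-(triisopropylsilyloxy)cyclobut-2-en-1-one, racemic (aryl = 5-(5,5-dimethyl-1,3-dioxan-2-yl)-2-methoxyphenyl) | CCOC(=C)C1C(=O)C(c2cc(C3OCC(C)(C)CO3)ccc2OC)=C1O[Si](C(C)C)(C(C)C)C(C)C | intermediate
9 | 2-aryl-5-ethoxy-3-(triisopropylsilyloxy)hexa-1,3,5-trien-1-one, ketenyl and ethoxyvinyl groups cis (dienylketene) | C=C(OCC)/C=C(O[Si](C(C)C)(C(C)C)C(C)C)\C(=C=O)c1cc(C2OCC(C)(C)CO2)ccc1OC | intermediate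
10 | 2-aryl-5-ethoxy-3-(triisopropylsilyloxy)cyclohexa-2,4-dien-1-one | CCOC1=CC(O[Si](C(C)C)(C(C)C)C(C)C)=C(c2cc(C3OCC(C)(C)CO3)ccc2OC)C(=O)C1 | intermediate
11 | 2-[5-(5,5-dimethyl-1,3-dioxan-2-yl)-2-methoxyphenyl]-5-ethoxy-3-(triisopropylsilyloxy)phenol | CCOc1cc(O)c(-c2cc(C3OCC(C)(C)CO3)ccc2OC)c(O[Si](C(C)C)(C(C)C)C(C)C)c1 | intermediate
12 | methyl 4-methoxyphenylacetate | COC(=O)Cc1ccc(OC)cc1 | starting material
13 | methyl (Z)-3-hydroxy-2-(4-methoxyphenyl)acrylate | COC(=O)/C(=C\O)c1ccc(OC)cc1 | intermediate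
14 | methyl (E)-2-(4-methoxyphenyl)-3-(tosyloxy)acrylate | COC(=O)/C(=C/OS(=O)(=O)c1ccc(C)cc1)c1ccc(OC)cc1 | intermediate
15 | methyl (E)-3-{2-[5-(5,5-dimethyl-1,3-dioxan-2-yl)-2-methoxyphenyl]-5-ethoxy-3-(triisopropylsilyloxy)phenoxy}-2-(4-methoxyphenyl)acrylate | COC(=O)/C(=C/Oc1cc(OCC)cc(O[Si](C(C)C)(C(C)C)C(C)C)c1-c1cc(C2OCC(C)(C)CO2)ccc1OC)c1ccc(OC)cc1 | intermediate
16 | (E)-3-{2-[5-(5,5-dimethyl-1,3-dioxan-2-yl)-2-methoxyphenyl]-5-ethoxy-3-(triisopropylsilyloxy)phenoxy}-2-(4-methoxyphenyl)acrylic acid | OC(=O)/C(=C/Oc1cc(OCC)cc(O[Si](C(C)C)(C(C)C)C(C)C)c1-c1cc(C2OCC(C)(C)CO2)ccc1OC)c1ccc(OC)cc1 | intermediate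
17 | mixed anhydride of 16 with trifluoroacetic acid | O=C(OC(=O)C(F)(F)F)/C(=C/Oc1cc(OCC)cc(O[Si](C(C)C)(C(C)C)C(C)C)c1-c1cc(C2OCC(C)(C)CO2)ccc1OC)c1ccc(OC)cc1 | intermediate
18 | 8-[5-(5,5-dimethyl-1,3-dioxan-2-yl)-2-methoxyphenyl]-5-ethoxy-3-(4-methoxyphenyl)-7-(triisopropylsilyloxy)-4H-chromen-4-one | COc1ccc(-c2coc3c(-c4cc(C5OCC(C)(C)CO5)ccc4OC)c(O[Si](C(C)C)(C(C)C)C(C)C)cc(OCC)c3c2=O)cc1 | intermediate
19 | 3-[5-ethoxy-3-(4-methoxyphenyl)-4-oxo-7-(triisopropylsilyloxy)-4H-chromen-8-yl]-4-methoxybenzaldehyde | COc1ccc(-c2coc3c(-c4cc(C=O)ccc4OC)c(O[Si](C(C)C)(C(C)C)C(C)C)cc(OCC)c3c2=O)cc1 | intermediate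
20 | 2,4,6-trihydroxyacetophenone | CC(=O)c1c(O)cc(O)cc1O | starting material
21 | 1-[2,4-bis(benzyloxy)-6-hydroxyphenyl]ethanone | CC(=O)c1c(O)cc(OCc2ccccc2)cc1OCc1ccccc1 | intermediate
22 | potassium 5-ethoxy-8-(5-formyl-2-methoxyphenyl)-3-(4-methoxyphenyl)-4-oxo-4H-chromen-7-olate | COc1ccc(-c2coc3c(-c4cc(C=O)ccc4OC)c([O-])cc(OCC)c3c2=O)cc1.[K+] | intermediate
23 | 8-{5-[(E)-3-(2,4-bis(benzyloxy)-6-hydroxyphenyl)-3-oxoprop-1-enyl]-2-methoxyphenyl}-5-ethoxy-7-hydroxy-3-(4-methoxyphenyl)-4H-chromen-4-one | COc1ccc(-c2coc3c(-c4cc(/C=C/C(=O)c5c(O)cc(OCc6ccccc6)cc5OCc7ccccc7)ccc4OC)c(O)cc(OCC)c3c2=O)cc1 | intermediate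
24 | 8-{5-[5,7-bis(benzyloxy)-4-oxo-4H-chromen-2-yl]-2-methoxyphenyl}-5-ethoxy-7-hydroxy-3-(4-methoxyphenyl)-4H-chromen-4-one | COc1ccc(-c2coc3c(-c4cc(-c5cc(=O)c6c(OCc7ccccc7)cc(OCc7ccccc7)cc6o5)ccc4OC)c(O)cc(OCC)c3c2=O)cc1 | intermediate
25 | 8-[5-(5,7-dihydroxy-4-oxo-4H-chromen-2-yl)-2-methoxyphenyl]-5,7-dihydroxy-3-(4-methoxyphenyl)-4H-chromen-4-one | COc1ccc(-c2coc3c(-c4cc(-c5cc(=O)c6c(O)cc(O)cc6o5)ccc4OC)c(O)cc(O)c3c2=O)cc1 | target

Total step count: 12. Longest linear sequence: 9 (steps 1, 2, 3, 6, 7, 8, 10, 11, 12).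

Steps most likely to fail

Step 3. The donor-stabilised cyclobutenone may open only sluggishly. Prolonged heating could then let the ketene dimerise, let it acylate the phenol as it forms, or let the siloxyalkyne rearrange to a silylketene.
- The fallback sets out from 5 and comes back at 11.
- It releases the same ketene 7 at room temperature by a photochemical Wolff rearrangement instead of a thermal ring opening.
- Ethyl vinyl ether is lithiated (t-BuLi, THF) and acylated with N-methoxy-N-methylacetamide to 3-ethoxybut-3-en-2-one F1.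
- LiN(SiMe3)2 and CF3CO2CH2CF3 convert it into 5-ethoxy-1,1,1-trifluorohex-5-ene-2,4-dione F2.
- Detrifluoroacetylative diazo transfer (MsN3, Et3N, H2O, MeCN) gives 1-diazo-3-ethoxybut-3-en-2-one F3.
- Irradiation of this diazoketone with 5 in ClCH2CH2Cl, then warming to 80 °C, should carry 7 through 8, 9 and 10 to 11.

Step 8. Several processes could outrun ring closure: ionisation of the acetal in the anhydrous acid, intermolecular trifluoroacetylation of the very electron-rich ring A, or slow rotation of the E acrylate into the reactive geometry.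
- The fallback sets out from 11 and comes back at 18.
- It installs the carbonyl carbon at C4a under neutral and basic conditions and makes steps 4 to 7 unnecessary.
- Magnesium-mediated ortho-formylation (MgCl2, Et3N, paraformaldehyde, MeCN, reflux; Casnati–Skattebøl) can only strike C4a and gives 3-[5-(5,5-dimethyl-1,3-dioxan-2-yl)-2-methoxyphenyl]-6-ethoxy-2-hydroxy-4-(triisopropylsilyloxy)benzaldehyde F4.
- 4-Methoxybenzylmagnesium chloride (2.2 equiv, THF, 0 °C) gives the racemic benzylic carbinol F5.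
- MnO2 in CH2Cl2 oxidises it to the deoxybenzoin F6.
- Me2NCH(OMe)2 in toluene at 90 °C adds C2 and closes the pyranone to 18, which is hydrolysed as in the second stage of step 8.

Step 10. Hydroxide may add to C2 of the pyranone and open the isoflavone, either before desilylation has built up the protective phenoxide or during the long condensation.
- The fallback sets out from 19 and comes back at 24.
- It replaces the aldol logic by an acyl transfer under a non-nucleophilic base.
- Pinnick oxidation (NaClO2, NaH2PO4, 2-methyl-2-butene, t-BuOH–H2O) gives the benzoic acid F7.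
- EDC·HCl and DMAP couple it with 21 to the aryl ester F8.
- Baker–Venkataraman rearrangement (LiN(SiMe3)2, THF, –78 → –20 °C) gives the 1,3-diketone F9.
- p-TsOH·H2O in toluene at 80 °C cyclodehydrates it to the silylated flavone–isoflavone F10.
- Bu4NF with AcOH in THF then gives 24.

Further compounds
F1 | step 3 | 3-ethoxybut-3-en-2-one | C=C(OCC)C(C)=O
F2 | step 3 | 5-ethoxy-1,1,1-trifluorohex-5-ene-2,4-dione | C=C(OCC)C(=O)CC(=O)C(F)(F)F
F3 | step 3 | 1-diazo-3-ethoxybut-3-en-2-one | C=C(OCC)C(=O)C=[N+]=[N-]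
F4 | step 8 | 3-[5-(5,5-dimethyl-1,3-dioxan-2-yl)-2-methoxyphenyl]-6-ethoxy-2-hydroxy-4-(triisopropylsilyloxy)benzaldehyde | CCOc1cc(O[Si](C(C)C)(C(C)C)C(C)C)c(-c2cc(C3OCC(C)(C)CO3)ccc2OC)c(O)c1C=O
F5 | step 8 | 6-[5-(5,5-dimethyl-1,3-dioxan-2-yl)-2-methoxyphenyl]-3-ethoxy-2-[1-hydroxy-2-(4-methoxyphenyl)ethyl]-5-(triisopropylsilyloxy)phenol, racemic | CCOc1cc(O[Si](C(C)C)(C(C)C)C(C)C)c(-c2cc(C3OCC(C)(C)CO3)ccc2OC)c(O)c1C(O)Cc1ccc(OC)cc1
F6 | step 8 | 1-{3-[5-(5,5-dimethyl-1,3-dioxan-2-yl)-2-methoxyphenyl]-6-ethoxy-2-hydroxy-4-(triisopropylsilyloxy)phenyl}-2-(4-methoxyphenyl)ethanone | CCOc1cc(O[Si](C(C)C)(C(C)C)C(C)C)c(-c2cc(C3OCC(C)(C)CO3)ccc2OC)c(O)c1C(=O)Cc1ccc(OC)cc1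
F7 | step 10 | 3-[5-ethoxy-3-(4-methoxyphenyl)-4-oxo-7-(triisopropylsilyloxy)-4H-chromen-8-yl]-4-methoxybenzoic acid | COc1ccc(-c2coc3c(-c4cc(C(=O)O)ccc4OC)c(O[Si](C(C)C)(C(C)C)C(C)C)cc(OCC)c3c2=O)cc1
F8 | step 10 | 2-acetyl-3,5-bis(benzyloxy)phenyl 3-[5-ethoxy-3-(4-methoxyphenyl)-4-oxo-7-(triisopropylsilyloxy)-4H-chromen-8-yl]-4-methoxybenzoate | COc1ccc(-c2coc3c(-c4cc(C(=O)Oc5cc(OCc6ccccc6)cc(OCc6ccccc6)c5C(C)=O)ccc4OC)c(O[Si](C(C)C)(C(C)C)C(C)C)cc(OCC)c3c2=O)cc1
F9 | step 10 | 1-[2,4-bis(benzyloxy)-6-hydroxyphenyl]-3-{3-[5-ethoxy-3-(4-methoxyphenyl)-4-oxo-7-(triisopropylsilyloxy)-4H-chromen-8-yl]-4-methoxyphenyl}propane-1,3-dione | COc1ccc(-c2coc3c(-c4cc(C(=O)CC(=O)c5c(O)cc(OCc6ccccc6)cc5OCc7ccccc7)ccc4OC)c(O[Si](C(C)C)(C(C)C)C(C)C)cc(OCC)c3c2=O)cc1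
F10 | step 10 | 8-{5-[5,7-bis(benzyloxy)-4-oxo-4H-chromen-2-yl]-2-methoxyphenyl}-5-ethoxy-3-(4-methoxyphenyl)-7-(triisopropylsilyloxy)-4H-chromen-4-one | COc1ccc(-c2coc3c(-c4cc(-c5cc(=O)c6c(OCc7ccccc7)cc(OCc7ccccc7)cc6o5)ccc4OC)c(O[Si](C(C)C)(C(C)C)C(C)C)cc(OCC)c3c2=O)cc1
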